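The route rests on cutting the ten-membered carbocycle at C6–C7 and C1–C10. It exploits that O1 and O6, together with the C4–C5 epoxide oxygen and the C10 methyl, lie on one face of this ring, the face on which a one-carbon bridge can span C1 and C6. A thermal [6+4] cycloaddition of 4-methyltropone (C1–C6, C4 methyl, bridge carbon) with (E)-2-silyloxypenta-1,3-diene (C7–C10) forms both bonds, closes the perimeter as a bicyclo[4.4.1]undecatrienone and sets C1, C6 and C10 at once. Two retentive Baeyer–Villiger oxidations later trade the carbonyl bridge for the two oxygens; an oxalate tether on O6 then delivers the butenolide.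

Key step: step 5

Remark on the chemistry: germacrane numbering (ring C1–C10, lactone carbons C11–C13) is used for all intermediates, the bridge carbon is called Cb, and "top face" means the face of the ten-membered perimeter that carries Cb in 7. The thermal cycloaddition is not enantioselective, so 7 is racemic (its SMILES shows the enantiomer carried on) and the single enantiomer is secured at step 6.

Step 1
Reactants: 1 4-methylanisole
Product: 2 1-methoxy-4-methylcyclohexa-1,4-diene
Conditions: Li, NH3 (l), t-BuOH, THF, −33 °C
Reagents that add atoms: none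
Why: Birch reduction of the anisole gives the 2,5-dihydro isomer, in which the enol ether and the methyl-substituted alkene are not conjugated.

Step 2
Reactants: 2 1-methoxy-4-methylcyclohexa-1,4-diene
Product: 3 7,7-dichloro-1-methoxy-4-methylbicyclo[4.1.0]hept-3-ene (racemic, cis ring fusion)
Conditions: CHCl3, KOt-Bu, pentane, −20 → 0 °C
Reagents that add atoms: chloroform, ClC(Cl)Cl
Why: Dichlorocarbene, made by α-elimination from chloroform, cyclopropanates the electron-rich enol ether double bond in preference to the trisubstituted alkene ([2+1] cycloaddition).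

Step 3
Reactants: 3 7,7-dichloro-1-methoxy-4-methylbicyclo[4.1.0]hept-3-ene
Product: 4 4-methyltropone (4-methylcyclohepta-2,4,6-trien-1-one)
Conditions: pyridine, H2O, 100 °C
Reagents that add atoms: water, O
Why: Methoxy-assisted electrocyclic ring opening of the dichlorocyclopropane (cyclopropyl-to-allyl cation ring expansion), hydrolysis of the oxocarbenium ion and loss of two HCl give the aromatic tropone, a known route from dihydroanisoles to tropones.

Step 4
Reactants: 5 (E)-pent-3-en-2-one
Product: 6 (E)-2-(tert-butyldimethylsilyloxy)penta-1,3-diene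
Conditions: TBSOTf, Et3N, CH2Cl2, 0 °C
Reagents that add atoms: tert-butyldimethylsilyl triflate, CC(C)(C)[Si](C)(C)OS(=O)(=O)C(F)(F)F
Why: Soft enolisation toward the methyl group with silyl triflate and amine (silyl enol ether formation) gives the cross-conjugated dienol ether and leaves the E alkene in place.

Step 5
Reactants: 4 4-methyltropone; 6 (E)-2-(tert-butyldimethylsilyloxy)penta-1,3-diene
Product: 7 (±)-8-(tert-butyldimethylsilyloxy)-4,10-dimethylbicyclo[4.4.1]undeca-2,4,8-trien-11-one, C10 methyl on the face of the carbonyl bridge Cb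
Conditions: toluene, 110 °C, sealed tube, 6 in excess, BHT (cat.)
Reagents that add atoms: none
Why: A concerted, thermally allowed [6π+4π] cycloaddition joins the two α-carbons of the tropone suprafacially to the termini of the s-cis diene, forming C6–C7 and C1–C10; the closest known reaction type is the thermal exo-selective [6+4] cycloaddition of tropones with 1,3-dienes, 2-silyloxydienes included. Both new rings, the cycloheptene ring C6–C7–C8–C9–C10–C1–Cb and with it the ten-membered perimeter C1–C10, close in this single pericyclic event, which also creates the C8=C9 enol ether. C1 and C6 are set cis to one another by the suprafacial use of the planar tropone, and C10 is set by the exo transition state, which keeps the diene backbone away from the triene and so places the E methyl on the face of Cb. The step needs periselectivity for [6+4] over [4+2], exo selectivity, and the orientation in which the CH2 terminus bonds to the tropone α-carbon that becomes C6. Exo selectivity follows from the repulsive secondary orbital interaction of the endo mode; the orientation follows from polarisation, since bonding of the nucleophilic enol ether β-carbon (the CH2 terminus) to the α-carbon nearer the ring methyl lets the developing negative charge of the tropone rest on oxygen and on carbons that carry no methyl, but this bias is small. The product is racemic.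

Step 6
Reactants: 7 (±)-bridged trienone silyl enol ether
Product: 8 C8 spiro-ketal with (4R,5R)-4,5-diphenyl-1,3-dioxolane of 4,10-dimethylbicyclo[4.4.1]undeca-2,4-diene-8,11-dione, single diastereomer with the bicyclic configuration of the target
Conditions: (R,R)-hydrobenzoin, TsOH (cat.), CH2Cl2, 4 Å MS, rt; separation of the two diastereomeric ketals by chromatography
Reagents that add atoms: (R,R)-hydrobenzoin, O[C@H](c1ccccc1)[C@H](O)c1ccccc1
Why: Acid-catalysed exchange of the enol ether with the diol (ketalisation through the C8 oxocarbenium ion) masks C8 while the hindered bridging ketone stays free, and the C2-symmetric auxiliary turns the racemate into two separable diastereomers (classical resolution), of which the one shown is kept.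

Step 7
Reactants: 8 dienone ketal
Product: 9 C2–C3 dihydro compound (C4=C5 alkene, bridging ketone, C8 ketal)
Conditions: 2-nitrobenzenesulfonylhydrazide, Et3N, CH2Cl2, rt
Reagents that add atoms: none
Why: Diimide reduction delivers H2 by a concerted syn transfer to the cis-disubstituted C2=C3 bond far faster than to the trisubstituted C4=C5 bond and does not touch ketone or ketal.

Step 8
Reactants: 9 enone ketal
Product: 11 epoxy lactone (4,5-epoxide on the top face, oxygen inserted between C1 and Cb), via epoxy ketone 10 (not isolated)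
Conditions: mCPBA, NaHCO3, CH2Cl2, 0 → 40 °C
Reagents that add atoms: 3-chloroperbenzoic acid, O=C(OO)c1cccc(Cl)c1
Why: Prilezhaev epoxidation should take place on the top face, which is the convex side of the C2–C5 bridge away from the C7–C10 bridge, and the following Baeyer–Villiger oxidation of the bridging ketone should insert oxygen next to C1 with retention, because C6 is deactivated as a migrating group by the epoxide oxygen on C5.

Step 9
Reactants: 11 epoxy lactone
Product: 13 hydroxy methyl ketone (ten-membered ring, C1–OH and C6–COCH3 on the top face), via Weinreb amide 12 (not isolated)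
Conditions: MeNH(OMe)·HCl, i-PrMgCl, THF, −20 °C; then MeMgBr, −20 → 0 °C; aq. NH4Cl
Reagents that add atoms: methylmagnesium bromide, C[Mg]Br
Why: Aminolysis of the bridged lactone by the magnesium amide gives the Weinreb amide, and the chelated adduct of MeMgBr (Weinreb ketone synthesis) collapses to the methyl ketone only on quench, which avoids both over-addition and base-induced enolisation toward C6 next to the epoxide.

Step 10
Reactants: 13 hydroxy methyl ketone
Product: 14 C1 tert-butyldimethylsilyl ether
Conditions: TBSCl, imidazole, DMF, 35 °C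
Reagents that add atoms: tert-butyldimethylsilyl chloride, CC(C)(C)[Si](C)(C)Cl
Why: Silyl ether formation at the only free hydroxyl under weakly basic conditions.

Step 11
Reactants: 14 silyl ether methyl ketone
Product: 15 C6 acetate
Conditions: CF3CO3H, Na2HPO4, CH2Cl2, 0 °C
Reagents that add atoms: trifluoroperacetic acid, OOC(=O)C(F)(F)F
Why: Baeyer–Villiger oxidation of the methyl ketone, in which the secondary carbon C6 migrates in preference to methyl and with retention of configuration, so that the former bridge carbon leaves the skeleton as the carbonyl of a C6 acetate.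

Step 12
Reactants: 15 C6 acetate
Product: 16 C6 alcohol (C1–OTBS, 4,5-epoxide, C8 ketal)
Conditions: K2CO3 (cat.), MeOH, 0 °C
Reagents that add atoms: none
Why: Base-catalysed transesterification removes the acetate, while silyl ether, ketal and epoxide are stable to cold methanolic carbonate.

Step 13
Reactants: 16 C6 alcohol; 17 methyl chlorooxoacetate
Product: 18 C6 methyl oxalate
Conditions: pyridine, CH2Cl2, −20 °C
Reagents that add atoms: none
Why: O-Acylation of the C6 alcohol by the acid chloride attaches the two carbons that become C12 and C11.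

Step 14
Reactants: 18 C6 methyl oxalate
Product: 19 8-oxo C6 methyl oxalate
Conditions: H2 (1 atm), Pd(OH)2/C, EtOAc, rt
Reagents that add atoms: none
Why: Hydrogenolysis of the two benzylic C–O bonds of the ketal frees the C8 ketone without acid or base, so that epoxide, oxalate and silyl ether are untouched.

Step 15
Reactants: 19 8-oxo C6 methyl oxalate
Product: 20 11-hydroxy-8-oxo-7(11)-en-12,6-olide (3-hydroxybutenolide fused at C6–C7)
Conditions: LiN(SiMe3)2, THF, −78 °C; AcOH quench at −78 °C; recovered 19 is recycled
Reagents that add atoms: none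
Why: Proposed new method: deprotonation at C7 gives a lithium enolate that should attack the distal ester carbonyl of the oxalate in a 5-exo-trig acyl substitution, expelling methoxide and leaving the C7=C11 enol of an α-keto lactone whose acidity drives the reaction, the low temperature being chosen so that ring closure outruns β-elimination of the oxalate and any C9 enolate simply returns ketone on quench; the closest known reaction types are the crossed Claisen condensation of ketone enolates with dialkyl oxalates and the Dieckmann-type closure of acyloxy carbonyl compounds to tetronic acids.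

Step 16
Reactants: 20 3-hydroxybutenolide
Product: 21 C11 enol triflate
Conditions: Tf2O, 2,6-lutidine, CH2Cl2, −78 °C
Reagents that add atoms: triflic anhydride, O=S(=O)(OS(=O)(=O)C(F)(F)F)C(F)(F)F
Why: O-Sulfonylation of the acidic enol hydroxyl (enol triflate formation) activates C11 for cross-coupling.

Step 17
Reactants: 21 C11 enol triflate; 22 (tributylstannyl)methanol
Product: 23 13-hydroxy-8-oxo-7(11)-en-12,6-olide
Conditions: Pd2(dba)3, AsPh3, CuI, LiCl, NMP, 40 °C
Reagents that add atoms: none
Why: Stille coupling of the electron-poor vinyl triflate with the α-hydroxymethylstannane, which transfers the oxygenated methyl group in preference to butyl, attaches C13 to C11.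

Step 18
Reactants: 23 13-hydroxy compound
Product: 24 13-acetoxy-8-oxo-7(11)-en-12,6-olide
Conditions: Ac2O, pyridine, DMAP (cat.), CH2Cl2, 0 °C
Reagents that add atoms: acetic anhydride, CC(=O)OC(C)=O
Why: Acetylation of the primary allylic alcohol by nucleophilic catalysis.

Step 19
Reactants: 24 13-acetoxy-8-oxo compound
Product: 25 (8S)-8-hydroxy compound (hydroxyl on the top face)
Conditions: (R)-2-methyl-CBS-oxazaborolidine, catecholborane, toluene, −78 °C
Reagents that add atoms: none
Why: Corey–Bakshi–Shibata reduction gives 1,2-reduction of the enone-type ketone under catalyst control; with the alkenyl carbon C7 as the large and C9H2 as the small substituent the (R)-catalyst should deliver hydride to the face that gives the 8S alcohol.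

Step 20
Reactants: 25 (8S)-alcohol; 26 methacryloyl chloride
Product: 27 8-O-methacrylate, C1 silyl ether
Conditions: Et3N, DMAP (cat.), CH2Cl2, 0 °C
Reagents that add atoms: none
Why: Acylation of the secondary allylic alcohol with the acid chloride under DMAP catalysis (esterification).

Step 21
Reactants: 27 silyl-protected target
Product: 28 target, (1S,4R,5S,6S,8S,10R)-13-acetoxy-4,5-epoxy-1-hydroxy-8-(methacryloyloxy)germacr-7(11)-en-12,6-olide
Conditions: HF·pyridine, pyridine, THF, 0 °C → rt
Reagents that add atoms: none
Why: Fluoride-mediated cleavage of the silyl ether with pyridine-buffered HF, conditions under which the ester groups and the trisubstituted epoxide should survive.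

Compound list
1 | 4-methylanisole | COc1ccc(C)cc1 | starting material
2 | 1-methoxy-4-methylcyclohexa-1,4-diene | COC1=CCC(C)=CC1 | intermediate
3 | 7,7-dichloro-1-methoxy-4-methylbicyclo[4.1.0]hept-3-ene (racemic, cis-fused) | COC12CC=C(C)CC1C2(Cl)Cl | intermediate
4 | 4-methyltropone | O=C1C=CC(C)=CC=C1 | intermediate
5 | (E)-pent-3-en-2-one | C/C=C/C(C)=O | starting material
6 | (E)-2-(tert-butyldimethylsilyloxy)penta-1,3-diene | C=C(O[Si](C)(C)C(C)(C)C)/C=C/C | intermediate
7 | (±)-8-(tert-butyldimethylsilyloxy)-4,10-dimethylbicyclo[4.4.1]undeca-2,4,8-trien-11-one, C10 methyl syn to Cb (racemic; enantiomer carried on is shown) | CC(C)(C)[Si](C)(C)OC1=C[C@@H](C)[C@@H]2C=CC(C)=C[C@H](C1)C2=O | intermediate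
8 | C8 (R,R)-hydrobenzoin ketal of 4,10-dimethylbicyclo[4.4.1]undeca-2,4-diene-8,11-dione, single diastereomer | O1[C@H](c2ccccc2)[C@@H](c2ccccc2)OC13C[C@@H](C)[C@@H]4C=CC(C)=C[C@H](C3)C4=O | intermediate
9 | 2,3-dihydro compound: C4=C5 alkene, bridging ketone, C8 ketal | O1[C@H](c2ccccc2)[C@@H](c2ccccc2)OC13C[C@@H](C)[C@@H]4CCC(C)=C[C@H](C3)C4=O | intermediate
10 | epoxy ketone: 4,5-epoxide on the top face, bridging ketone, C8 ketal | O1[C@H](c2ccccc2)[C@@H](c2ccccc2)OC13C[C@@H](C)[C@@H]4CC[C@@]5(C)O[C@H]5[C@H](C3)C4=O | intermediate (not isolated)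
11 | epoxy lactone: C1–O–C(=O)–C6 bridge, 4,5-epoxide, C8 ketal | O1[C@H](c2ccccc2)[C@@H](c2ccccc2)OC13C[C@@H](C)[C@@H]4CC[C@@]5(C)O[C@H]5[C@H](C3)C(=O)O4 | intermediate
12 | Weinreb amide: C1–OH, C6–C(=O)N(OMe)Me, 4,5-epoxide, C8 ketal | O1[C@H](c2ccccc2)[C@@H](c2ccccc2)OC13C[C@@H](C)[C@@H](O)CC[C@@]4(C)O[C@H]4[C@H](C3)C(=O)N(C)OC | intermediate (not isolated)
13 | hydroxy methyl ketone: C1–OH, C6–COCH3 | O1[C@H](c2ccccc2)[C@@H](c2ccccc2)OC13C[C@@H](C)[C@@H](O)CC[C@@]4(C)O[C@H]4[C@H](C3)C(C)=O | intermediate
14 | C1 TBS ether of the methyl ketone | O1[C@H](c2ccccc2)[C@@H](c2ccccc2)OC13C[C@@H](C)[C@@H](O[Si](C)(C)C(C)(C)C)CC[C@@]4(C)O[C@H]4[C@H](C3)C(C)=O | intermediate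
15 | C6 acetate, C1 TBS ether | O1[C@H](c2ccccc2)[C@@H](c2ccccc2)OC13C[C@@H](C)[C@@H](O[Si](C)(C)C(C)(C)C)CC[C@@]4(C)O[C@H]4[C@H](C3)OC(C)=O | intermediate
16 | C6 alcohol, C1 TBS ether, 4,5-epoxide, C8 ketal | O1[C@H](c2ccccc2)[C@@H](c2ccccc2)OC13C[C@@H](C)[C@@H](O[Si](C)(C)C(C)(C)C)CC[C@@]4(C)O[C@H]4[C@H](C3)O | intermediate
17 | methyl chlorooxoacetate | COC(=O)C(=O)Cl | starting material
18 | C6 methyl oxalate, C8 ketal | O1[C@H](c2ccccc2)[C@@H](c2ccccc2)OC13C[C@@H](C)[C@@H](O[Si](C)(C)C(C)(C)C)CC[C@@]4(C)O[C@H]4[C@H](C3)OC(=O)C(=O)OC | intermediate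
19 | 8-oxo C6 methyl oxalate | O=C1C[C@@H](C)[C@@H](O[Si](C)(C)C(C)(C)C)CC[C@@]2(C)O[C@H]2[C@H](C1)OC(=O)C(=O)OC | intermediate
20 | 11-hydroxy-8-oxo-7(11)-en-12,6-olide, C1 TBS ether, 4,5-epoxide | O=C1C[C@@H](C)[C@@H](O[Si](C)(C)C(C)(C)C)CC[C@@]2(C)O[C@H]2[C@H]2OC(=O)C(O)=C12 | intermediate
21 | C11 enol triflate | O=C1C[C@@H](C)[C@@H](O[Si](C)(C)C(C)(C)C)CC[C@@]2(C)O[C@H]2[C@H]2OC(=O)C(OS(=O)(=O)C(F)(F)F)=C12 | intermediate
22 | (tributylstannyl)methanol | CCCC[Sn](CCCC)(CCCC)CO | starting material
23 | 13-hydroxy-8-oxo-7(11)-en-12,6-olide | O=C1C[C@@H](C)[C@@H](O[Si](C)(C)C(C)(C)C)CC[C@@]2(C)O[C@H]2[C@H]2OC(=O)C(CO)=C12 | intermediate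
24 | 13-acetoxy-8-oxo-7(11)-en-12,6-olide | O=C1C[C@@H](C)[C@@H](O[Si](C)(C)C(C)(C)C)CC[C@@]2(C)O[C@H]2[C@H]2OC(=O)C(COC(C)=O)=C12 | intermediate
25 | (8S)-13-acetoxy-8-hydroxy-7(11)-en-12,6-olide, C1 TBS ether | O[C@H]1C[C@@H](C)[C@@H](O[Si](C)(C)C(C)(C)C)CC[C@@]2(C)O[C@H]2[C@H]2OC(=O)C(COC(C)=O)=C12 | intermediate
26 | methacryloyl chloride | C=C(C)C(=O)Cl | starting material
27 | 8-O-methacrylate, C1 TBS ether | C=C(C)C(=O)O[C@H]1C[C@@H](C)[C@@H](O[Si](C)(C)C(C)(C)C)CC[C@@]2(C)O[C@H]2[C@H]2OC(=O)C(COC(C)=O)=C12 | intermediate
28 | (1S,4R,5S,6S,8S,10R)-13-acetoxy-4,5-epoxy-1-hydroxy-8-(methacryloyloxy)germacr-7(11)-en-12,6-olide | C=C(C)C(=O)O[C@H]1C[C@@H](C)[C@@H](O)CC[C@@]2(C)O[C@H]2[C@H]2OC(=O)C(COC(C)=O)=C12 | target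

Total step count: 21. Longest linear sequence: 20 steps (steps 1–3 and 5–21, from 1 to 28).

Steps most likely to fail

1. Step 15 (bears the label). What may go wrong: the C7 enolate expels the oxalate from C6 (β-elimination to a C6=C7 enone) faster than it closes the ring, or the base enolises mainly toward C9. The fallback uses known chemistry, a crossed Claisen condensation on a substrate whose C6 oxygen cannot leave. It sets out from 16: TMSCl and imidazole give the C6 trimethylsilyl ether F1; hydrogenolysis as in step 14 gives the β-silyloxy ketone F2; LiN(SiMe3)2 and dimethyl oxalate (THF, −78 → 0 °C) give the C7 methoxalyl ketone F3 beside its C9 isomer. Pyridine-buffered HF·pyridine then cleaves the trimethylsilyl ether of F3, the freed C6 hydroxyl lactonises onto the keto ester, and the route is rejoined at 20; the C9 isomer cannot lactonise and is removed. Regiocontrol is given up in exchange for an enolate that cannot eliminate.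

2. Step 5. What may go wrong: the diene adds in the reversed orientation (CH(CH3) terminus to the α-carbon near the ring methyl), it reacts across one C=C bond of the tropone in a [4+2] sense, or the silyl enol ether is lost on long heating. In the fallback the same two bonds are made one after the other at low temperature, as an anionic double Michael annulation. It sets out from 4 and 5: the kinetic lithium dienolate of 5 (LDA, THF, −78 °C) adds 1,8 to 4 and gives 4-methyl-2-[(E)-2-oxopent-3-enyl]cyclohepta-3,5-dien-1-one F4; in this fully anionic addition the preference for the α-carbon nearer the methyl should be larger than in the concerted reaction. DBU or catalytic KOt-Bu then closes F4 by intramolecular Michael addition of its α'-enolate to the enone, giving the bicyclic diketone F5; the ring closure is reversible, so the C10 methyl can settle on the less hindered top face. Ketalisation of F5 with (R,R)-hydrobenzoin (TsOH, benzene, Dean–Stark) and separation of the diastereomers rejoins the route at 8.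

3. Step 8. What may go wrong: migration of C6 instead of C1, so that oxygen enters on the C6 side of the bridge and the later steps would protect the wrong hydroxyls. The fallback sets out from 9 and carries the regioisomeric lactone F6 through the same operations with the order of protection reversed. Ring opening as in step 9, through the Weinreb amide F7, gives the hydroxy ketone F8 (C6–OH, C1 acetyl). TESCl and imidazole give the triethylsilyl ether F9; Baeyer–Villiger oxidation as in step 11 gives the C1 acetate F10; methanolysis gives the C1 alcohol F11; TBSCl and imidazole give the bis-silyl ether F12. Selective cleavage of the triethylsilyl ether (HF·pyridine, pyridine, THF, 0 °C) returns to the route at 16.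

Further compounds
F1 | step 15 | C6 trimethylsilyl ether of 16 | O1[C@H](c2ccccc2)[C@@H](c2ccccc2)OC13C[C@@H](C)[C@@H](O[Si](C)(C)C(C)(C)C)CC[C@@]4(C)O[C@H]4[C@H](C3)O[Si](C)(C)C
F2 | step 15 | 8-oxo compound with C6–OTMS and C1–OTBS | O=C1C[C@@H](C)[C@@H](O[Si](C)(C)C(C)(C)C)CC[C@@]2(C)O[C@H]2[C@H](C1)O[Si](C)(C)C
F3 | step 15 | C7 methoxalyl ketone, drawn as its enol | O=C1C[C@@H](C)[C@@H](O[Si](C)(C)C(C)(C)C)CC[C@@]2(C)O[C@H]2[C@@H](O[Si](C)(C)C)C1=C(O)C(=O)OC
F4 | step 5 | 4-methyl-2-[(E)-2-oxopent-3-enyl]cyclohepta-3,5-dien-1-one (racemic) | O=C1C(CC(=O)/C=C/C)C=C(C)C=CC1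
F5 | step 5 | (±)-4,10-dimethylbicyclo[4.4.1]undeca-2,4-diene-8,11-dione, C10 methyl syn to Cb | O=C1C[C@@H](C)[C@@H]2C=CC(C)=C[C@H](C1)C2=O
F6 | step 8 | regioisomeric epoxy lactone, C6–O–C(=O)–C1 bridge | O1[C@H](c2ccccc2)[C@@H](c2ccccc2)OC13C[C@@H](C)[C@@H]4CC[C@@]5(C)O[C@H]5[C@H](C3)OC4=O
F7 | step 8 | Weinreb amide at C1 with C6–OH | O1[C@H](c2ccccc2)[C@@H](c2ccccc2)OC13C[C@@H](C)[C@@H](C(=O)N(C)OC)CC[C@@]4(C)O[C@H]4[C@H](C3)O
F8 | step 8 | hydroxy ketone: C6–OH, C1–COCH3 | O1[C@H](c2ccccc2)[C@@H](c2ccccc2)OC13C[C@@H](C)[C@@H](C(C)=O)CC[C@@]4(C)O[C@H]4[C@H](C3)O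
F9 | step 8 | C6 triethylsilyl ether of F8 | O1[C@H](c2ccccc2)[C@@H](c2ccccc2)OC13C[C@@H](C)[C@@H](C(C)=O)CC[C@@]4(C)O[C@H]4[C@H](C3)O[Si](CC)(CC)CC
F10 | step 8 | C1 acetate, C6 triethylsilyl ether | O1[C@H](c2ccccc2)[C@@H](c2ccccc2)OC13C[C@@H](C)[C@@H](OC(C)=O)CC[C@@]4(C)O[C@H]4[C@H](C3)O[Si](CC)(CC)CC
F11 | step 8 | C1 alcohol, C6 triethylsilyl ether | O1[C@H](c2ccccc2)[C@@H](c2ccccc2)OC13C[C@@H](C)[C@@H](O)CC[C@@]4(C)O[C@H]4[C@H](C3)O[Si](CC)(CC)CC
F12 | step 8 | bis-silyl ether: C1–OTBS, C6–OTES | O1[C@H](c2ccccc2)[C@@H](c2ccccc2)OC13C[C@@H](C)[C@@H](O[Si](C)(C)C(C)(C)C)CC[C@@]4(C)O[C@H]4[C@H](C3)O[Si](CC)(CC)CC
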